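**Strategy.** The route rests on disconnecting the peroxide O–C5 bond of the 1,2-dioxolane. Ring carbon C5 bears a methyl group next to a ring oxygen, which is what Markovnikov addition of oxygen to a C5=CH2 group leaves behind. Mercury diacetate therefore closes the ring in one operation: the C3 hydroperoxide attacks the activated methylidene, creating the dioxolane, the O–C5 bond and the C5 stereocentre, with the CH2–Hg group as the future methyl. The precursor is an open-chain tertiary (3S)-hydroperoxide carrying the C5 methylidene, the complete (7R) diene chain and a silyl-protected C1 alcohol; C3 comes from (S)-mevalonolactone through invertive perhydrolysis of an oxetane.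

Key step: step 14

Atom labels: C1 is the carboxyl carbon, C3 and C5 are the ring carbons, C7 is the methyl-bearing chain carbon, and C12=C13 and C16=C17 are the alkenes.

Assumption: Lewis-acid perhydrolysis of the 2,2-disubstituted oxetane is taken to proceed with inversion at the quaternary carbon, so the (S)-lactone is the matching enantiomer.

**Route**

Step 1
Reactants: 1 (S)-mevalonolactone
Product: 2 (3S)-3,5-dihydroxy-N-methoxy-N,3-dimethylpentanamide
Conditions: MeNH(OMe)·HCl, AlMe3, CH2Cl2, 0 °C → rt; aqueous work-up, used at once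
Reagents that add atoms: N,O-dimethylhydroxylamine hydrochloride, CNOC.Cl
Why: Weinreb aminolysis of the lactone with the aluminium amide opens the ring at the acyl carbon only, so the tertiary carbinol centre is untouched, and immediate use forestalls relactonisation.

Step 2
Reactants: 2 (3S)-3,5-dihydroxy-N-methoxy-N,3-dimethylpentanamide
Product: 4 N-methoxy-N-methyl-2-[(2S)-2-methyloxetan-2-yl]acetamide, via primary tosylate 3 (not isolated)
Conditions: TsCl, Et3N, DMAP (cat.), CH2Cl2, 0 °C; then KOtBu, THF, 0 °C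
Reagents that add atoms: none
Why: Selective sulfonylation of the primary hydroxyl followed by intramolecular Williamson etherification (4-exo-tet) by the tertiary alkoxide closes the oxetane with retention, because the C–O bond of the quaternary carbon is never broken.

Step 3
Reactants: 5 (4E)-5-phenylpent-4-enoic acid
Product: 6 (4E)-5-phenylpent-4-en-1-ol
Conditions: LiAlH4, THF, 0 °C → rt
Reagents that add atoms: none
Why: Hydride reduction of the carboxylic acid gives the primary alcohol and leaves the styrenyl alkene untouched.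

Step 4
Reactants: 6 (4E)-5-phenylpent-4-en-1-ol
Product: 7 1-phenyl-5-{[(4E)-5-phenylpent-4-en-1-yl]sulfanyl}-1H-tetrazole
Conditions: 1-phenyl-1H-tetrazole-5-thiol, PPh3, DIAD, THF, 0 °C → rt
Reagents that add atoms: 1-phenyl-1H-tetrazole-5-thiol, Sc1nnnn1-c1ccccc1
Why: Mitsunobu thioetherification of a primary alcohol with the acidic tetrazole thiol is the standard entry to Julia–Kocienski reagents.

Step 5
Reactants: 7 1-phenyl-5-{[(4E)-5-phenylpent-4-en-1-yl]sulfanyl}-1H-tetrazole
Product: 8 1-phenyl-5-{[(4E)-5-phenylpent-4-en-1-yl]sulfonyl}-1H-tetrazole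
Conditions: 30% aq. H2O2, (NH4)6Mo7O24·4H2O (cat.), EtOH, 0 °C → rt
Reagents that add atoms: hydrogen peroxide, OO
Why: Molybdate-catalysed peroxide oxidation takes the sulfide to the sulfone chemoselectively in the presence of alkenes.

Step 6
Reactants: 9 (2R)-3-bromo-2-methylpropan-1-ol
Product: 10 (2R)-3-bromo-2-methylpropyl trifluoromethanesulfonate
Conditions: Tf2O, 2,6-lutidine, CH2Cl2, −78 °C; cold filtration, used crude at once
Reagents that add atoms: trifluoromethanesulfonic anhydride, O=S(=O)(OS(=O)(=O)C(F)(F)F)C(F)(F)F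
Why: Triflation of the primary alcohol at low temperature gives a leaving group far more reactive than the primary bromide in the same molecule, and the stereocentre is not involved.

Step 7
Reactants: 10 (2R)-3-bromo-2-methylpropyl trifluoromethanesulfonate; 11 5-bromopent-1-ene
Product: 13 (7R)-8-bromo-7-methyloct-1-ene, via pent-4-enylmagnesium bromide 12 (not isolated)
Conditions: 11, Mg, THF, rt; then 10, CuBr·SMe2 (5 mol%), Et2O/THF, −78 → −20 °C
Reagents that add atoms: none
Why: Copper-catalysed sp3–sp3 coupling of a Grignard reagent with a primary alkyl triflate proceeds at −78 to −20 °C, where the primary bromide is inert, so the bromide survives as the later Grignard handle.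

Step 8
Reactants: 13 (7R)-8-bromo-7-methyloct-1-ene
Product: 14 (6R)-7-bromo-6-methylheptanal
Conditions: O3, CH2Cl2, −78 °C; then PPh3, −78 °C → rt
Reagents that add atoms: ozone, [O-][O+]=O
Why: Ozonolysis with reductive work-up cleaves the only alkene to the aldehyde without touching the alkyl bromide or the stereocentre.

Step 9
Reactants: 8 1-phenyl-5-{[(4E)-5-phenylpent-4-en-1-yl]sulfonyl}-1H-tetrazole; 14 (6R)-7-bromo-6-methylheptanal
Product: 15 [(1E,5E,11R)-12-bromo-11-methyldodeca-1,5-dien-1-yl]benzene
Conditions: 8, KN(SiMe3)2, DME, −60 °C; then 14, −60 °C → rt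
Reagents that add atoms: none
Why: Julia–Kocienski olefination of an unbranched aldehyde with a 1-phenyltetrazolyl sulfone under potassium amide in DME is reliably E-selective and forms the C12=C13 alkene, while the β-branched primary bromide is too slow an electrophile to compete at this temperature.

Step 10
Reactants: 15 [(1E,5E,11R)-12-bromo-11-methyldodeca-1,5-dien-1-yl]benzene; 4 N-methoxy-N-methyl-2-[(2S)-2-methyloxetan-2-yl]acetamide
Product: 17 (4R,9E,13E)-4-methyl-1-[(2S)-2-methyloxetan-2-yl]-14-phenyltetradeca-9,13-dien-2-one, via chain Grignard reagent 16 (not isolated)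
Conditions: 15, Mg, THF, 40 °C; then 4, THF, −20 → 0 °C; aq. NH4Cl
Reagents that add atoms: none
Why: In this Weinreb ketone synthesis the primary alkylmagnesium bromide adds once to the amide through the stable chelated tetrahedral intermediate, the oxetane and the alkenes are inert to the Grignard reagent at 0 °C, and the C7 centre, one carbon away from magnesium, keeps its configuration.

Step 11
Reactants: 17 (4R,9E,13E)-4-methyl-1-[(2S)-2-methyloxetan-2-yl]-14-phenyltetradeca-9,13-dien-2-one
Product: 18 (2R)-2-methyl-2-[(4R,9E,13E)-4-methyl-2-methylidene-14-phenyltetradeca-9,13-dien-1-yl]oxetane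
Conditions: Ph3PCH3Br, KN(SiMe3)2, THF, 0 °C; then 17, −78 → 0 °C
Reagents that add atoms: methyltriphenylphosphonium bromide, C[P+](c1ccccc1)(c1ccccc1)c1ccccc1.[Br-]
Why: Wittig methylenation of an unhindered dialkyl ketone at low temperature is faster than enolisation, so β-elimination that would open the oxetane is avoided (the oxetane descriptor changes by priority only).

Step 12
Reactants: 18 (2R)-2-methyl-2-[(4R,9E,13E)-4-methyl-2-methylidene-14-phenyltetradeca-9,13-dien-1-yl]oxetane
Product: 19 (3S,7R,12E,16E)-3-hydroperoxy-3,7-dimethyl-5-methylidene-17-phenylheptadeca-12,16-dien-1-ol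
Conditions: anhydrous H2O2 in Et2O (excess), Me3SiOTf (0.2 equiv), −78 → 0 °C
Reagents that add atoms: hydrogen peroxide, OO
Why: In this Lewis-acid-promoted perhydrolysis of a 2,2-disubstituted oxetane the silyl triflate activates the ring oxygen and H2O2 attacks the tertiary carbon from the rear in an SN2-like opening of a tight ion pair, which sets C3 with inversion and frees the C1 hydroxyl.

Step 13
Reactants: 19 (3S,7R,12E,16E)-3-hydroperoxy-3,7-dimethyl-5-methylidene-17-phenylheptadeca-12,16-dien-1-ol
Product: 21 tert-butyl{[(3S,7R,12E,16E)-3-hydroperoxy-3,7-dimethyl-5-methylidene-17-phenylheptadeca-12,16-dien-1-yl]oxy}dimethylsilane, via bis-silyl compound 20 (not isolated)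
Conditions: TBSCl (2.5 equiv), imidazole, DMF, 0 °C → rt; then K2CO3, MeOH, 0 °C → rt
Reagents that add atoms: tert-butyldimethylsilyl chloride, CC(C)(C)[Si](C)(C)Cl
Why: Exhaustive silylation followed by mild basic methanolysis exploits the much greater lability of the peroxy–silicon bond (the peroxide anion is the better leaving group) over the alkyl silyl ether, so the two OH groups need not be told apart in the silylation itself.

Step 14
Reactants: 21 tert-butyl{[(3S,7R,12E,16E)-3-hydroperoxy-3,7-dimethyl-5-methylidene-17-phenylheptadeca-12,16-dien-1-yl]oxy}dimethylsilane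
Product: 22 acetoxy{[(3R,5R)-5-(2-{[tert-butyl(dimethyl)silyl]oxy}ethyl)-5-methyl-3-[(2R,7E,11E)-2-methyl-12-phenyldodeca-7,11-dien-1-yl]-1,2-dioxolan-3-yl]methyl}mercury
Conditions: Hg(OAc)2 (1.05 equiv), CH2Cl2, −20 → 0 °C
Reagents that add atoms: mercury diacetate, CC(=O)O[Hg]OC(C)=O
Why: Divalent mercury adds reversibly to the alkenes as a mercurinium ion, but only the one on the C5 methylidene has a nucleophile within reach, so the terminal oxygen of the C3 hydroperoxide opens it anti at the more substituted carbon C5, forming the O–C5 bond and leaving the C–Hg bond on the exocyclic carbon. The closest known reaction type is the cycloperoxymercuration of homoallylic hydroperoxides to mercuriomethyl 1,2-dioxolanes. The 1,2-dioxolane closes in the 5-exo-trig mode, and Markovnikov opening rules out the 6-endo 1,2-dioxane. The new C5 stereocentre is controlled by the C3 quaternary centre through an envelope transition state in which the larger silyloxyethyl arm sits pseudo-equatorial and the C6 chain ends up on the face of the C3 methyl. The step needs site selectivity among three alkenes, which the intramolecular nucleophile and the electron-rich 1,1-disubstituted alkene secure, and facial selectivity at C5, for which the substrate offers only the size difference between the methyl group and the arm. The C5 epimer is therefore expected as a co-product and is to be removed by chromatography after step 15.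

Step 15
Reactants: 22 acetoxy{[(3R,5R)-5-(2-{[tert-butyl(dimethyl)silyl]oxy}ethyl)-5-methyl-3-[(2R,7E,11E)-2-methyl-12-phenyldodeca-7,11-dien-1-yl]-1,2-dioxolan-3-yl]methyl}mercury
Product: 23 tert-butyl{2-[(3R,5R)-3,5-dimethyl-5-[(2R,7E,11E)-2-methyl-12-phenyldodeca-7,11-dien-1-yl]-1,2-dioxolan-3-yl]ethoxy}dimethylsilane
Conditions: NaBH4, 2 M aq. NaOH, CH2Cl2, 0 °C
Reagents that add atoms: none
Why: Alkaline hydridodemercuration replaces the C–Hg bond by C–H through an alkylmercury hydride and a short-lived primary radical, the di-tertiary peroxide has no α-hydrogen and is inert to borohydride, and a high hydride concentration at 0 °C keeps radical attack on the O–O bond in check.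

Step 16
Reactants: 23 tert-butyl{2-[(3R,5R)-3,5-dimethyl-5-[(2R,7E,11E)-2-methyl-12-phenyldodeca-7,11-dien-1-yl]-1,2-dioxolan-3-yl]ethoxy}dimethylsilane
Product: 24 2-[(3R,5R)-3,5-dimethyl-5-[(2R,7E,11E)-2-methyl-12-phenyldodeca-7,11-dien-1-yl]-1,2-dioxolan-3-yl]ethan-1-ol
Conditions: Bu4NF, THF, 0 °C → rt
Reagents that add atoms: none
Why: Fluoride cleaves the primary silyl ether, and the di-tertiary dialkyl peroxide is stable to fluoride and mild base.

Step 17
Reactants: 24 2-[(3R,5R)-3,5-dimethyl-5-[(2R,7E,11E)-2-methyl-12-phenyldodeca-7,11-dien-1-yl]-1,2-dioxolan-3-yl]ethan-1-ol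
Product: 26 2-[(3S,5R)-3,5-dimethyl-5-[(2R,7E,11E)-2-methyl-12-phenyldodeca-7,11-dien-1-yl]-1,2-dioxolan-3-yl]acetic acid, via dioxolane acetaldehyde 25 (not isolated)
Conditions: TEMPO (20 mol%), PhI(OAc)2 (2.2 equiv), MeCN/H2O 1:1, rt
Reagents that add atoms: water, O
Why: Nitroxyl-catalysed oxidation with PhI(OAc)2 in aqueous acetonitrile takes the primary alcohol through the aldehyde and its hydrate to the acid under near-neutral conditions that leave the peroxide and both alkenes intact (the C3 descriptor changes by priority only).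

**Compound list**

1 | (S)-mevalonolactone | O=C1C[C@](O)(C)CCO1 | starting material
2 | (3S)-3,5-dihydroxy-N-methoxy-N,3-dimethylpentanamide | CON(C)C(=O)C[C@](O)(C)CCO | intermediate
3 | (3S)-3-hydroxy-5-[methoxy(methyl)amino]-3-methyl-5-oxopentyl 4-methylbenzenesulfonate | CON(C)C(=O)C[C@](O)(C)CCOS(=O)(=O)c1ccc(C)cc1 | intermediate
4 | N-methoxy-N-methyl-2-[(2S)-2-methyloxetan-2-yl]acetamide | CON(C)C(=O)C[C@]1(C)CCO1 | intermediate
5 | (4E)-5-phenylpent-4-enoic acid | OC(=O)CC/C=C/c1ccccc1 | starting material
6 | (4E)-5-phenylpent-4-en-1-ol | OCCC/C=C/c1ccccc1 | intermediate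
7 | 1-phenyl-5-{[(4E)-5-phenylpent-4-en-1-yl]sulfanyl}-1H-tetrazole | C(CC/C=C/c1ccccc1)Sc1nnnn1-c1ccccc1 | intermediate
8 | 1-phenyl-5-{[(4E)-5-phenylpent-4-en-1-yl]sulfonyl}-1H-tetrazole | O=S(=O)(CCC/C=C/c1ccccc1)c1nnnn1-c1ccccc1 | intermediate
9 | (2R)-3-bromo-2-methylpropan-1-ol | C[C@H](CO)CBr | starting material
10 | (2R)-3-bromo-2-methylpropyl trifluoromethanesulfonate | C[C@H](COS(=O)(=O)C(F)(F)F)CBr | intermediate
11 | 5-bromopent-1-ene | C=CCCCBr | starting material
12 | pent-4-enylmagnesium bromide | C=CCCC[Mg]Br | intermediate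
13 | (7R)-8-bromo-7-methyloct-1-ene | C[C@H](CCCCC=C)CBr | intermediate
14 | (6R)-7-bromo-6-methylheptanal | C[C@H](CCCCC=O)CBr | intermediate
15 | [(1E,5E,11R)-12-bromo-11-methyldodeca-1,5-dien-1-yl]benzene | C[C@H](CCCC/C=C/CC/C=C/c1ccccc1)CBr | intermediate
16 | bromo[(2R,7E,11E)-2-methyl-12-phenyldodeca-7,11-dien-1-yl]magnesium | C[C@H](CCCC/C=C/CC/C=C/c1ccccc1)C[Mg]Br | intermediate
17 | (4R,9E,13E)-4-methyl-1-[(2S)-2-methyloxetan-2-yl]-14-phenyltetradeca-9,13-dien-2-one | C[C@H](CCCC/C=C/CC/C=C/c1ccccc1)CC(=O)C[C@]1(C)CCO1 | intermediate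
18 | (2R)-2-methyl-2-[(4R,9E,13E)-4-methyl-2-methylidene-14-phenyltetradeca-9,13-dien-1-yl]oxetane | C[C@H](CCCC/C=C/CC/C=C/c1ccccc1)CC(=C)C[C@]1(C)CCO1 | intermediate
19 | (3S,7R,12E,16E)-3-hydroperoxy-3,7-dimethyl-5-methylidene-17-phenylheptadeca-12,16-dien-1-ol | C[C@H](CCCC/C=C/CC/C=C/c1ccccc1)CC(=C)C[C@@](C)(CCO)OO | intermediate
20 | tert-butyl{[(3S,7R,12E,16E)-3-{[tert-butyl(dimethyl)silyl]peroxy}-3,7-dimethyl-5-methylidene-17-phenylheptadeca-12,16-dien-1-yl]oxy}dimethylsilane | C[C@H](CCCC/C=C/CC/C=C/c1ccccc1)CC(=C)C[C@@](C)(CCO[Si](C)(C)C(C)(C)C)OO[Si](C)(C)C(C)(C)C | intermediate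
21 | tert-butyl{[(3S,7R,12E,16E)-3-hydroperoxy-3,7-dimethyl-5-methylidene-17-phenylheptadeca-12,16-dien-1-yl]oxy}dimethylsilane | C[C@H](CCCC/C=C/CC/C=C/c1ccccc1)CC(=C)C[C@@](C)(CCO[Si](C)(C)C(C)(C)C)OO | intermediate
22 | acetoxy{[(3R,5R)-5-(2-{[tert-butyl(dimethyl)silyl]oxy}ethyl)-5-methyl-3-[(2R,7E,11E)-2-methyl-12-phenyldodeca-7,11-dien-1-yl]-1,2-dioxolan-3-yl]methyl}mercury (chain cis to the methyl on the other ring carbon) | C[C@H](CCCC/C=C/CC/C=C/c1ccccc1)C[C@]1(C[Hg]OC(C)=O)C[C@@](C)(CCO[Si](C)(C)C(C)(C)C)OO1 | intermediate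
23 | tert-butyl{2-[(3R,5R)-3,5-dimethyl-5-[(2R,7E,11E)-2-methyl-12-phenyldodeca-7,11-dien-1-yl]-1,2-dioxolan-3-yl]ethoxy}dimethylsilane | C[C@H](CCCC/C=C/CC/C=C/c1ccccc1)C[C@]1(C)C[C@@](C)(CCO[Si](C)(C)C(C)(C)C)OO1 | intermediate
24 | 2-[(3R,5R)-3,5-dimethyl-5-[(2R,7E,11E)-2-methyl-12-phenyldodeca-7,11-dien-1-yl]-1,2-dioxolan-3-yl]ethan-1-ol | C[C@H](CCCC/C=C/CC/C=C/c1ccccc1)C[C@]1(C)C[C@@](C)(CCO)OO1 | intermediate
25 | 2-[(3S,5R)-3,5-dimethyl-5-[(2R,7E,11E)-2-methyl-12-phenyldodeca-7,11-dien-1-yl]-1,2-dioxolan-3-yl]acetaldehyde | C[C@H](CCCC/C=C/CC/C=C/c1ccccc1)C[C@]1(C)C[C@@](C)(CC=O)OO1 | intermediate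
26 | 2-[(3S,5R)-3,5-dimethyl-5-[(2R,7E,11E)-2-methyl-12-phenyldodeca-7,11-dien-1-yl]-1,2-dioxolan-3-yl]acetic acid | C[C@H](CCCC/C=C/CC/C=C/c1ccccc1)C[C@]1(C)C[C@@](C)(CC(=O)O)OO1 | target

**Count**

Total step count: 17.
Longest linear sequence: 12 steps (steps 3–5 and 9–17; the branch from 9 through steps 6–17 is equally long).

**Steps most likely to fail**

1. Step 14. What may go wrong: weak facial discrimination at C5 during ring closure, and mercuration of the C12 or C16 alkenes or slow reversal of the adduct. Fallback: setting out from 21, N-bromosuccinimide in CH2Cl2 at −40 °C should form the same O–C5 bond by bromonium-induced 5-exo attack of the hydroperoxide, an irreversible closure run colder than the mercuration, to give the bromomethyl dioxolane F1. Bu3SnH at high concentration (Et3B, trace air, 0 °C) should then reduce the C–Br bond and return to the route at 23, with no organomercurial involved.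

2. Step 12. What may go wrong: ionisation at C3 ahead of peroxide delivery, which erodes the inversion or ends in elimination, and acid-promoted addition of H2O2 to the methylidene. Fallback: setting out from 18, Co(acac)2-catalysed Mukaiyama–Isayama hydroperoxysilylation (O2, Et3SiH, ClCH2CH2Cl, rt) should place a triethylsilylperoxy group on C5 with Markovnikov regiochemistry to give the silyl peroxide F2 as both C5 epimers. Bu4NF at 0 °C should free the tertiary hydroperoxide F3. Catalytic Me3SiOTf (CH2Cl2, −78 °C) should then let that hydroperoxide open the oxetane at C3 from the rear in a 5-exo closure, giving alcohol 24 together with its C5 epimer F4; after separation the route is rejoined at 24. This variant never exposes the alkenes to free H2O2 and acid, at the price of no control at C5 and possible competition from the styrenyl alkene in the cobalt step.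

3. Step 15. What may go wrong: the primary radical formed on loss of mercury attacks the neighbouring O–O bond (ring-opening to an epoxide) faster than it is reduced. Fallback: setting out from 22, iododemercuration (I2, CH2Cl2, 0 °C), which leaves the alkenes alone, should give the iodomethyl dioxolane F5. Reduction with neat Bu3SnH (Et3B, trace air, 0 °C) supplies a much higher hydrogen-donor concentration and should return to the route at 23.

Further compounds
F1 | step 14 | tert-butyl{2-[(3R,5R)-5-(bromomethyl)-3-methyl-5-[(2R,7E,11E)-2-methyl-12-phenyldodeca-7,11-dien-1-yl]-1,2-dioxolan-3-yl]ethoxy}dimethylsilane | C[C@H](CCCC/C=C/CC/C=C/c1ccccc1)C[C@]1(CBr)C[C@@](C)(CCO[Si](C)(C)C(C)(C)C)OO1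
F2 | step 12 | triethyl{[(2RS,4R,9E,13E)-2,4-dimethyl-1-[(2S)-2-methyloxetan-2-yl]-14-phenyltetradeca-9,13-dien-2-yl]peroxy}silane | C[C@H](CCCC/C=C/CC/C=C/c1ccccc1)CC(C)(OO[Si](CC)(CC)CC)C[C@]1(C)CCO1
F3 | step 12 | (2RS,4R,9E,13E)-2-hydroperoxy-2,4-dimethyl-1-[(2S)-2-methyloxetan-2-yl]-14-phenyltetradeca-9,13-diene | C[C@H](CCCC/C=C/CC/C=C/c1ccccc1)CC(C)(OO)C[C@]1(C)CCO1
F4 | step 12 | 2-[(3R,5S)-3,5-dimethyl-5-[(2R,7E,11E)-2-methyl-12-phenyldodeca-7,11-dien-1-yl]-1,2-dioxolan-3-yl]ethan-1-ol | C[C@H](CCCC/C=C/CC/C=C/c1ccccc1)C[C@@]1(C)C[C@@](C)(CCO)OO1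
F5 | step 15 | tert-butyl{2-[(3R,5R)-5-(iodomethyl)-3-methyl-5-[(2R,7E,11E)-2-methyl-12-phenyldodeca-7,11-dien-1-yl]-1,2-dioxolan-3-yl]ethoxy}dimethylsilane | C[C@H](CCCC/C=C/CC/C=C/c1ccccc1)C[C@]1(CI)C[C@@](C)(CCO[Si](C)(C)C(C)(C)C)OO1
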